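(The readings are simulated on assumed constants.)

In a one-step world substrate would keep falling until it was gone, but in Tuesday's run it stood at 73.1 % after 5.00 min and still at 69.2 % after 12.0 min. So I took reagent to have two takers, substrate and partner, each at a rate proportional to c(reagent).

| setting | Tuesday's | Thursday's | Friday's | Sunday's | grey | blue | amber | ochre |
|---|---|---|---|---|---|---|---|---|
| substrate | 0.10 M | 0.050 M | 0.20 M | 0.10 M | 0.10 M | 0.10 M | 0.10 M (fed, over 10 min) | 0.10 M |
| reagent | 1 equiv | 1 equiv | 1 equiv | 0.50 equiv | 1.00 equiv (fed, over 10 min) | 1.00 equiv | 1.00 equiv | 1.00 equiv (in portions, 2, over 10 min) |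
| gas | 7.8 mM (held) | 7.8 mM (held) | 7.8 mM (held) | 7.8 mM (held) | 7.8 mM (held) | 7.8 mM (held) | 7.8 mM (held) | 7.8 mM (held) |
| remark | run made earlier | run made earlier | run made earlier | run made earlier | all else is in the flask from the start; the feed brings no volume worth counting | everything together at the start | all else is in the flask from the start; the feed brings no volume worth counting | first portion at the start, last at 10 min |
| time |  |  |  |  | 12 min | 12 min | 12 min | 12 min |

- Tuesday's (time / min: product / %, substrate / %): 1.00: 2.4, 92.2; 2.00: 8.7, 86.1; 5.00: 24.3, 73.1; 12.0: 32.1, 69.2
- Thursday's (time / min: product / %, substrate / %): 3.00: 9.2, 91.7; 6.00: 13.0, 82.8; 10.0: 19.7, 82.1; 12.0: 17.4, 82.1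
- Friday's (time / min: product / %, substrate / %): 1.00: 5.1, 82.3; 2.00: 11.6, 75.4; 5.00: 31.5, 58.1; 12.0: 45.8, 50.6
- Sunday's (time / min: product / %, substrate / %): 1.50: 3.2, 93.9; 4.00: 8.5, 88.5; 8.00: 13.7, 84.5; 12.0: 13.8, 84.9

(standard deviation of a reading: 1 percentage point)

* the best flask by amount of product, in percent of the substrate charged; "all alike" if 1.5 percentage points covers them all (grey / blue / amber / ochre / all alike)
* amount of product at the end, in percent of the substrate charged, grey
* amount of product at the end, in percent of the substrate charged, blue
* amount of product at the end, in percent of the substrate charged, amber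
* amount of product at the end, in percent of the substrate charged, ochre

- at the start none of partner is dissolved
- candidate steps: substrate + reagent -> open intermediate; reagent + partner -> second intermediate; open intermediate + second intermediate -> product; gas <-> partner

Dividing one rate by the other removes time and c(reagent). While c(partner) holds steady, L, the logarithm of charged over remaining substrate, grows by a fixed amount for each mole of reagent spent on partner. I assumed that Tuesday's reagent was spent by the end, which gave L = 0.368. At 1 equiv the reagent spent on partner equals the substrate left, so the split, L per reagent spent on partner, was 5.32 L mol⁻¹. Friday's run read 6.73 L mol⁻¹.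

The split ignores how reagent arrives, so grey's ceiling was Tuesday's loss of 30.8 %, which I also expected from blue. Age tightens this, since Tuesday's reagent had earned 0.406 of L by 2.00 min and 0.851 by 5.00 min. In grey, 70.0 % of the reagent ended older than 5.00 min and the rest between those ages. Rounding the ages up and then down, and reading lost substrate as product, bracketed grey between 23.2 % and 29.7 %. Ochre's two ages gave 22.8 %. I made no number for amber, whose substrate arrives late.

The forecast chose blue, with grey 15 % (11 % to 19 %, below my floor), blue 31.5 %, amber 18.5 % and ochre 19 %, saying “Grey keeps reagent low”.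

The flasks gave grey 23.9 %, blue 31.5 %, amber 15.2 % and ochre 21.0 %, with blue best.

    substrate + reagent → open intermediate (k = 0.0160 L mol⁻¹ s⁻¹)
    reagent + partner → second intermediate (k = 0.480 L mol⁻¹ s⁻¹)
    open intermediate + second intermediate → product (k = 2.10 L mol⁻¹ s⁻¹)
    gas ⇌ partner, rate k4*(csat - [partner]) (kL = 0.0720 s⁻¹)

Grey's product lay just above my floor. With 76 % of its substrate and 20 % of its reagent left at 12.0 min, grey read a split of 5.05 L mol⁻¹, against Tuesday's 5.32 L mol⁻¹. A neighbour of blue charged with 0.17 M of substrate, at the same equivalents, kept 55.1 % of its substrate and 3.5 % of its reagent. The same reckoning on it gives 6.79 L mol⁻¹, close to Friday's 6.73 L mol⁻¹, and its product stood at 44.6 %.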